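| setting | Thursday's | Saturday's | Sunday's | flask |
|---|---|---|---|---|
| left-handed substrate | 0.035 M | 0.078 M | 0.052 M | 0.052 M |
| right-handed substrate | 0.035 M | 0.078 M | 0.052 M | 0.052 M |
| reagent | 0.0312 M | 0.0312 M | 0.0312 M | 0.0312 M |
| free catalyst | 0.10 mM | 0.10 mM | 0.20 mM | 0.10 mM |
| remark | run made earlier | run made earlier | run made earlier |  |
| time |  |  |  | 20 min |

| run | time / min | left-handed product / % | right-handed product / % |
|---|---|---|---|
| Thursday's | 2.50 | 2.0 | 0.5 |
| Thursday's | 8.00 | 3.3 | 1.3 |
| Thursday's | 12.0 | 3.9 | 2.0 |
| Thursday's | 20.0 | 3.1 | 2.8 |
| Saturday's | 2.50 | 1.6 | 0.3 |
| Saturday's | 8.00 | 3.8 | 1.9 |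
| Saturday's | 12.0 | 3.7 | 2.0 |
| Saturday's | 20.0 | 2.7 | 2.7 |
| Sunday's | 5.00 | 6.7 | 1.7 |
| Sunday's | 10.0 | 6.6 | 3.7 |
| Sunday's | 15.0 | 6.0 | 4.0 |
| Sunday's | 20.0 | 5.1 | 4.9 |

(standard deviation of a reading: 0.3 percentage points)

- free catalyst is single-handed; left-handed substrate and right-handed substrate are mirror images of each other, charged as a racemate, each of them at the stated concentration
- the analysis behind the earlier runs scatters by 0.3 percentage points, standard deviation
- an excess is the difference of the two amounts in percent of their sum
- an excess is below zero if the other one leads

- excess of left-handed product over right-handed product in the product at 1.0 min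
- excess of left-handed product over right-handed product in the product at 20 min
- part of the left-handed substrate and right-handed substrate charged together that has reacted at 20 min

If left-handed and right-handed product together stand at 5.90% of the charge at 12.0 min and at 5.90% at 20.0 min, then Thursday's run reads as stalled with 94.1% of its two substrates together unreacted. I take that as a catalyst that stops working, so I count what it does before then.

1. I take the rate as pseudo-first-order in left-handed substrate and proportional to working catalyst, at the reagent charge of 0.0312 M that Thursday's, Saturday's and Sunday's runs and the flask share. Integrated, the logarithm of charged over remaining left-handed substrate is then a single number for a given catalyst charge, and I take it as proportional to that charge.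

2. I count all product as coming from left-handed substrate. The last readings then give 0.126 on Thursday, 0.114 on Saturday, close despite different substrate charges, and 0.223 on Sunday. Pooled, with Sunday's doubled catalyst halved, that is 0.117 for the flask: my catalyst dose, the logarithm of charged over remaining left-handed substrate.

3. Left-handed substrate is half of the charge, so I expect 5.53% reacted in the flask at 20 min.

4. One number is not enough. At Thursday's steady total, left-handed product falls from 3.9% to 3.1%, so the excess runs on a second clock, and I commit to no excess.

The forecast gives an excess of 72% at 1.0 min and 2.5% at 20 min, and 5.7% reacted, a reacted part above mine: “So the reaction is first order in substrate, and the catalyst dies, giving a plateau conversion proportional to catalyst loading.”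

The flask gives an excess of 86.5% at 1.0 min, above the forecast, then an excess of 6.53% and 6.09% reacted at 20 min. By their interconversion alone, both ways together, the two products relax with a half-life of 3.57 min, short against 20 min. The 88% of the flask's left-handed substrate still there at 20.0 min makes a dose of 0.128 beside my 0.117.

    reagent + free catalyst + right-handed substrate → free catalyst + right-handed product (k = 220 M⁻² min⁻¹)
    left-handed product ⇌ right-handed product (k = 0.0970 min⁻¹)
    reagent + free catalyst + left-handed substrate → free catalyst + left-handed product (k = 10000 M⁻² min⁻¹)
    reagent + free catalyst → spent catalyst B (k = 3.10 M⁻¹ min⁻¹)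
    free catalyst → spent catalyst A (k = 0.130 min⁻¹)

A neighbouring flask holds 4.0 × 10⁻⁴ M of free catalyst, so my dose scales to 0.469 and gives 18.7% reacted. Computed, 17.2% has reacted there at 20 min, with 66% of its left-handed substrate and 42.1% of its reagent left.

The earlier runs and the new flask stem from a simulated flask with made-up constants; scatter was added.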